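**Retrosynthetic overview**
Numbering used here: lactone O1–C2(=O)–C3–C4–C5 (methyl on C5); side chain C1′ (OH) to C11′ (3-furyl), with C4′ (OH, CH3), C5′=C6′ and C8′=C9′.
Last disconnection is C5′=C6′: cross-metathesis of the vinyl carbinol of the lactone half with a 3-furyl 1,4-diene, itself made by carboalumination of pent-1-en-4-yne and Negishi coupling to 3-bromofuran.
The lactone half comes from (S)-linalool, which supplies C4′ with its configuration, C1′–C6′, C5, the 5-methyl and C4 (the (E)-methyl of its isopropylidene end).
Key disconnection: C3–C4 and O1–C5 in one operation, a [3+2] annulation of the acetic acid dianion (C,O-dinucleophile) onto a 2,3-epoxy triflate (C4/C5 dielectrophile). The enabling feature is that O1 on C5 and the hydroxyl on C1′ sit anti on neighbouring carbons, the signature of a trans-trisubstituted C5–C1′ oxirane opened at its tertiary carbon with inversion, and C4 is an allylic methyl that SeO2 can oxidise, so one Sharpless epoxidation sets both stereocentres.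
Ring order: furan bought; oxirane (temporary, step 3); γ-lactone (step 5, at the expense of the oxirane).

Key step: step 5

Assumption: (S)-(+)-linalool is bought in high enantiomeric purity, and its stereocentre becomes C4′ unchanged.

**Route**

Step 1
Reactants: 1 (S)-(+)-linalool, (3S)-3,7-dimethylocta-1,6-dien-3-ol
Product: 2 (3S)-3,7-dimethyl-3-[(triethylsilyl)oxy]octa-1,6-diene
Conditions: Et3SiOTf, 2,6-lutidine, CH2Cl2, −78 → 0 °C
Reagents that add atoms: triethylsilyl trifluoromethanesulfonate, CC[Si](CC)(CC)OS(=O)(=O)C(F)(F)F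
Why: Silylation of a tertiary alcohol with a silyl triflate and a hindered pyridine base is standard, and the ether keeps the C4′ oxygen from opening the later oxirane (which would give tetrahydrofuran ethers) and from binding titanium in step 3.

Step 2
Reactants: 2 (3S)-3,7-dimethyl-3-[(triethylsilyl)oxy]octa-1,6-diene
Product: 3 (2E,6S)-2,6-dimethyl-6-[(triethylsilyl)oxy]octa-2,7-dien-1-ol
Conditions: SeO2 (cat.), t-BuOOH, salicylic acid (cat.), CH2Cl2, 0 °C → rt
Reagents that add atoms: tert-butyl hydroperoxide, CC(C)(C)OO
Why: Riley allylic oxidation (ene reaction of SeO2, then [2,3]-sigmatropic shift of the allylseleninic acid) hydroxylates the (E)-methyl of a trisubstituted isopropylidene group with high (E)-selectivity, the vinyl group has no allylic hydrogen, and t-BuOOH returns selenium to its tetravalent state, so the methyl destined to be lactone C4 becomes a primary allylic alcohol.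

Step 3
Reactants: 3 (2E,6S)-2,6-dimethyl-6-[(triethylsilyl)oxy]octa-2,7-dien-1-ol
Product: 4 [(2R,3R)-2-methyl-3-{(3S)-3-methyl-3-[(triethylsilyl)oxy]pent-4-en-1-yl}oxiran-2-yl]methanol
Conditions: Ti(OiPr)4 (cat.), diisopropyl D-(−)-tartrate (cat.), t-BuOOH, 4 Å molecular sieves, CH2Cl2, −20 °C
Reagents that add atoms: tert-butyl hydroperoxide, CC(C)(C)OO
Why: Sharpless asymmetric epoxidation, for which (E)-2-methylallylic alcohols are among the best substrates: the D-(−)-tartrate titanium catalyst should deliver oxygen under reagent control to the face that gives the (2R,3R)-oxirane, which sets C1′ as it will stay and C5 in the configuration that one inversion will correct, while the vinyl group, lacking a directing hydroxyl, is untouched.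

Step 4
Reactants: 4 [(2R,3R)-2-methyl-3-{(3S)-3-methyl-3-[(triethylsilyl)oxy]pent-4-en-1-yl}oxiran-2-yl]methanol
Product: 5 [(2R,3R)-2-methyl-3-{(3S)-3-methyl-3-[(triethylsilyl)oxy]pent-4-en-1-yl}oxiran-2-yl]methyl trifluoromethanesulfonate
Conditions: Tf2O, 2,6-lutidine, CH2Cl2, −78 °C; cold aqueous wash, used at once
Reagents that add atoms: trifluoromethanesulfonic anhydride, O=S(=O)(OS(=O)(=O)C(F)(F)F)C(F)(F)F
Why: O-Sulfonylation of the primary alcohol at low temperature; the triflate is chosen because the carbon is neopentyl-like (bonded to the fully substituted oxirane carbon) and needs the best leaving group, and with no hydrogen on the neighbouring carbon no elimination can compete.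

Step 5
Reactants: 5 [(2R,3R)-2-methyl-3-{(3S)-3-methyl-3-[(triethylsilyl)oxy]pent-4-en-1-yl}oxiran-2-yl]methyl trifluoromethanesulfonate; 6 acetic acid
Product: 10 (5S)-5-{(1R,4S)-1-hydroxy-4-methyl-4-[(triethylsilyl)oxy]hex-5-en-1-yl}-5-methyloxolan-2-one, via dilithioacetate 7 (not isolated), via lithium epoxy carboxylate 8 (not isolated), via epoxy acid 9 (not isolated)
Conditions: 6, LiN(iPr)2 (2 equiv per 6), THF/DMPU, 0 → 40 °C; 5, −78 → 0 °C; 1 M aq. HCl to pH 3, 0 °C → rt
Reagents that add atoms: none
Why: The carbon of dilithioacetate 7 should displace triflate at C4 (SN2; no β-hydrogen is available for elimination and at −78 °C triflate departure is far faster than attack on the oxirane) to give carboxylate 8 with the C3–C4 bond in place, and on acidification the carboxyl oxygen of 9 attacks the protonated oxirane at its tertiary carbon C5 from the back side, releasing the oxirane oxygen as the C1′ hydroxyl. The closest known reaction types are the C-alkylation of carboxylic acid dianions by primary sulfonates and halides and the spontaneous lactonisation of 4,5-epoxy acids seen when 4-enoic acids are epoxidised with peracids. The γ-lactone closes 5-exo-tet at C5 with the oxirane as leaving group; no other ring is formed. C5 becomes (S) by inversion of the (2R) oxirane carbon, so its controlling element is the epoxidation of step 3 relayed stereospecifically, and C1′ keeps its C–O bond and stays (R), which gives the anti O1/C1′–OH arrangement directly. The step needs C- over O-alkylation (the carbanion centre of the dianion is by far the more nucleophilic), substitution at C4 before any oxirane opening (secured by the triflate), and opening at C5 and not C1′ (the 5-exo ring size and the cation-stabilising tertiary carbon point the same way, while 6-endo attack at C1′ is doubly disfavoured); the silyl ether keeps O4′ from competing for the oxirane.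

Step 6
Reactants: 10 (5S)-5-{(1R,4S)-1-hydroxy-4-methyl-4-[(triethylsilyl)oxy]hex-5-en-1-yl}-5-methyloxolan-2-one
Product: 11 (5S)-5-[(1R,4S)-1,4-dihydroxy-4-methylhex-5-en-1-yl]-5-methyloxolan-2-one
Conditions: HF·pyridine, pyridine, THF, 0 °C → rt
Reagents that add atoms: none
Why: Fluoride-mediated cleavage of the silyl ether (Si–F bond formation) under pyridine buffering should leave the γ-lactone and the acid-sensitive tertiary allylic alcohol intact and frees the hydroxyl that favours the metathesis.

Step 7
Reactants: 12 pent-1-en-4-yne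
Product: 15 (3E)-4-methylhepta-3,6-dien-1-ol, via alkenyldimethylalane 13 (not isolated), via lithium alkenylalanate 14 (not isolated)
Conditions: Me3Al, Cp2ZrCl2 (cat.), CH2Cl2, 0 °C → rt; n-BuLi, THF, −30 °C; oxirane, −30 → 0 °C; 1 M aq. HCl, 0 °C
Reagents that add atoms: trimethylaluminium, C[Al](C)C; oxirane, C1CO1
Why: Zirconium-catalysed carboalumination (Negishi carboalumination) adds methyl and aluminium syn across the terminal alkyne with aluminium on the terminal carbon, giving the (E)-trisubstituted alkenylalane (the isolated monosubstituted alkene is carbometallated far more slowly), and conversion into the alanate with n-BuLi makes the alkenyl group nucleophilic enough to open oxirane with retention of the double-bond geometry.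

Step 8
Reactants: 15 (3E)-4-methylhepta-3,6-dien-1-ol
Product: 16 (4E)-7-iodo-4-methylhepta-1,4-diene
Conditions: I2, PPh3, imidazole, CH2Cl2, 0 °C → rt
Reagents that add atoms: iodine, II
Why: Appel-type iodination, in which the alkoxyphosphonium ion formed from PPh3 and I2 is displaced by iodide at the primary carbon (SN2) without touching either alkene.

Step 9
Reactants: 16 (4E)-7-iodo-4-methylhepta-1,4-diene; 17 3-bromofuran
Product: 19 3-[(3E)-4-methylhepta-3,6-dien-1-yl]furan, via alkylzinc iodide 18 (not isolated)
Conditions: Zn dust, Me3SiCl (cat.), THF/DMA, 40 °C; then 17, Pd(dppf)Cl2 (cat.), 50 °C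
Reagents that add atoms: none
Why: Negishi coupling: zinc inserts into the primary C–I bond and the alkylzinc iodide transmetallates to the arylpalladium bromide formed from 3-bromofuran and zerovalent palladium, the wide-bite-angle dppf ligand favouring reductive elimination over β-hydride elimination, while both alkenes are inert.

Step 10
Reactants: 11 (5S)-5-[(1R,4S)-1,4-dihydroxy-4-methylhex-5-en-1-yl]-5-methyloxolan-2-one; 19 3-[(3E)-4-methylhepta-3,6-dien-1-yl]furan
Product: 20 (5S)-5-[(1R,4S,5E,8E)-11-(furan-3-yl)-1,4-dihydroxy-4,8-dimethylundeca-5,8-dien-1-yl]-5-methyloxolan-2-one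
Conditions: second-generation Hoveyda–Grubbs catalyst (cat.), 1,4-benzoquinone (cat.), 19 in excess, CH2Cl2, 40 °C
Reagents that add atoms: none
Why: Olefin cross-metathesis: the unhindered monosubstituted alkene of 19 initiates readily while the vinyl group of 11, next to a quaternary carbinol carbon, homodimerises slowly and so should enter the cross reaction selectively; the trisubstituted alkene, furan, lactone and free hydroxyls are tolerated, the (E)-geometry at C5′=C6′ is the sterically enforced outcome next to the quaternary carbon, and benzoquinone suppresses ruthenium hydride migration in the skipped diene.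

**Compound list**
1 | (S)-(+)-linalool, (3S)-3,7-dimethylocta-1,6-dien-3-ol | C=C[C@@](C)(O)CCC=C(C)C | starting material
2 | (3S)-3,7-dimethyl-3-[(triethylsilyl)oxy]octa-1,6-diene | C=C[C@@](C)(O[Si](CC)(CC)CC)CCC=C(C)C | intermediate
3 | (2E,6S)-2,6-dimethyl-6-[(triethylsilyl)oxy]octa-2,7-dien-1-ol | C=C[C@@](C)(O[Si](CC)(CC)CC)CC/C=C(\C)CO | intermediate
4 | [(2R,3R)-2-methyl-3-{(3S)-3-methyl-3-[(triethylsilyl)oxy]pent-4-en-1-yl}oxiran-2-yl]methanol | C=C[C@@](C)(O[Si](CC)(CC)CC)CC[C@H]1O[C@]1(C)CO | intermediate
5 | [(2R,3R)-2-methyl-3-{(3S)-3-methyl-3-[(triethylsilyl)oxy]pent-4-en-1-yl}oxiran-2-yl]methyl trifluoromethanesulfonate | C=C[C@@](C)(O[Si](CC)(CC)CC)CC[C@H]1O[C@]1(C)COS(=O)(=O)C(F)(F)F | intermediate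
6 | acetic acid | CC(=O)O | starting material
7 | dilithioacetate (dilithium salt of the acetic acid dianion) | [Li]CC(=O)O[Li] | intermediate
8 | lithium 3-[(2R,3R)-2-methyl-3-{(3S)-3-methyl-3-[(triethylsilyl)oxy]pent-4-en-1-yl}oxiran-2-yl]propanoate | C=C[C@@](C)(O[Si](CC)(CC)CC)CC[C@H]1O[C@]1(C)CCC(=O)[O-].[Li+] | intermediate
9 | 3-[(2R,3R)-2-methyl-3-{(3S)-3-methyl-3-[(triethylsilyl)oxy]pent-4-en-1-yl}oxiran-2-yl]propanoic acid | C=C[C@@](C)(O[Si](CC)(CC)CC)CC[C@H]1O[C@]1(C)CCC(=O)O | intermediate
10 | (5S)-5-{(1R,4S)-1-hydroxy-4-methyl-4-[(triethylsilyl)oxy]hex-5-en-1-yl}-5-methyloxolan-2-one | C=C[C@@](C)(O[Si](CC)(CC)CC)CC[C@@H](O)[C@]1(C)CCC(=O)O1 | intermediate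
11 | (5S)-5-[(1R,4S)-1,4-dihydroxy-4-methylhex-5-en-1-yl]-5-methyloxolan-2-one | C=C[C@@](C)(O)CC[C@@H](O)[C@]1(C)CCC(=O)O1 | intermediate
12 | pent-1-en-4-yne | C=CCC#C | starting material
13 | dimethyl[(1E)-2-methylpenta-1,4-dien-1-yl]alane | C=CC/C(C)=C/[Al](C)C | intermediate
14 | lithium butyl(dimethyl)[(1E)-2-methylpenta-1,4-dien-1-yl]alanate | [Li+].C=CC/C(C)=C/[Al-](C)(C)CCCC | intermediate
15 | (3E)-4-methylhepta-3,6-dien-1-ol | C=CC/C(C)=C/CCO | intermediate
16 | (4E)-7-iodo-4-methylhepta-1,4-diene | C=CC/C(C)=C/CCI | intermediate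
17 | 3-bromofuran | Brc1ccoc1 | starting material
18 | [(3E)-4-methylhepta-3,6-dien-1-yl]zinc iodide | C=CC/C(C)=C/CC[Zn]I | intermediate
19 | 3-[(3E)-4-methylhepta-3,6-dien-1-yl]furan | C=CC/C(C)=C/CCc1ccoc1 | intermediate
20 | (5S)-5-[(1R,4S,5E,8E)-11-(furan-3-yl)-1,4-dihydroxy-4,8-dimethylundeca-5,8-dien-1-yl]-5-methyloxolan-2-one | C/C(=C\CCc1ccoc1)C/C=C/[C@@](C)(O)CC[C@@H](O)[C@]1(C)CCC(=O)O1 | target

**Step count and risks**
Total: 10 steps. Longest linear sequence: 7 steps (steps 1–6 and 10, from 1 to 20); the furan diene branch is 3 steps (steps 7–9).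

Steps most likely to fail:

1. Step 5. Substitution at the neopentyl-like carbon may be slower than decomposition of the triflate or base-induced opening of the oxirane, and partial ionisation of the tertiary oxirane carbon on acidification would erode the inversion. The fallback sets out from 3 and returns at 10; it makes the C3–C4 bond at an unhindered allylic carbon before any oxirane exists. Bromination of 3 (CBr4, PPh3, CH2Cl2, 0 °C) should give (3S,6E)-8-bromo-3,7-dimethyl-3-[(triethylsilyl)oxy]octa-1,6-diene F1. Its SN2 reaction with the lithium enolate of tert-butyl acetate F2 (from t-BuOAc and LiN(iPr)2, THF, −78 °C) should give tert-butyl (4E,8S)-4,8-dimethyl-8-[(triethylsilyl)oxy]deca-4,9-dienoate F3. Shi epoxidation (D-fructose-derived ketone, KHSO5, K2CO3 buffer, MeCN/dimethoxymethane/water, 0 °C) should epoxidise only the trisubstituted alkene and, by the spiro transition-state model, give tert-butyl 3-[(2R,3R)-2-methyl-3-{(3S)-3-methyl-3-[(triethylsilyl)oxy]pent-4-en-1-yl}oxiran-2-yl]propanoate F4. Catalytic camphorsulfonic acid in CH2Cl2 at 0 °C then closes the lactone 5-exo with inversion and loss of 2-methylpropene to give 10.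

2. Step 2. Over-oxidation to the enal, attack at the allylic methylene, stalled conversion or partial loss of the silyl ether may erode the yield. The fallback sets out from 2 and returns at 3; it builds the (E)-allylic alcohol by olefination instead of C–H oxidation. Chemoselective epoxidation of the trisubstituted alkene (mCPBA, NaHCO3, CH2Cl2, 0 °C) should give triethyl{[(3S)-5-(3,3-dimethyloxiran-2-yl)-3-methylpent-1-en-3-yl]oxy}silane F5 (both oxirane epimers serve). Cleavage with H5IO6 (THF/water, 0 °C) should give (4S)-4-methyl-4-[(triethylsilyl)oxy]hex-5-enal F6 and acetone. Wittig reaction with Ph3P=C(CH3)CO2Et (toluene, 80 °C) should give ethyl (2E,6S)-2,6-dimethyl-6-[(triethylsilyl)oxy]octa-2,7-dienoate F7, and reduction with i-Bu2AlH (CH2Cl2, −78 °C) gives 3.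

3. Step 9. Zinc insertion may be incomplete or the alkylzinc may be protonated, and β-hydride elimination or alkene migration may compete in the coupling. The fallback sets out from 16 and 17 and returns at 19; it reverses the polarity and uses no catalyst. Bromine–lithium exchange on 17 (n-BuLi, THF, −78 °C) should give 3-furyllithium F8, which is alkylated by the primary iodide 16 (THF/DMPU, −78 → −40 °C, kept cold to avoid migration of lithium to C2 of the furan) to give 19.

Further compounds
F1 | step 5 | (3S,6E)-8-bromo-3,7-dimethyl-3-[(triethylsilyl)oxy]octa-1,6-diene | C=C[C@@](C)(O[Si](CC)(CC)CC)CC/C=C(\C)CBr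
F2 | step 5 | lithium enolate of tert-butyl acetate | C=C(O[Li])OC(C)(C)C
F3 | step 5 | tert-butyl (4E,8S)-4,8-dimethyl-8-[(triethylsilyl)oxy]deca-4,9-dienoate | C=C[C@@](C)(O[Si](CC)(CC)CC)CC/C=C(\C)CCC(=O)OC(C)(C)C
F4 | step 5 | tert-butyl 3-[(2R,3R)-2-methyl-3-{(3S)-3-methyl-3-[(triethylsilyl)oxy]pent-4-en-1-yl}oxiran-2-yl]propanoate | C=C[C@@](C)(O[Si](CC)(CC)CC)CC[C@H]1O[C@]1(C)CCC(=O)OC(C)(C)C
F5 | step 2 | triethyl{[(3S)-5-(3,3-dimethyloxiran-2-yl)-3-methylpent-1-en-3-yl]oxy}silane | C=C[C@@](C)(O[Si](CC)(CC)CC)CCC1OC1(C)C
F6 | step 2 | (4S)-4-methyl-4-[(triethylsilyl)oxy]hex-5-enal | C=C[C@@](C)(O[Si](CC)(CC)CC)CCC=O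
F7 | step 2 | ethyl (2E,6S)-2,6-dimethyl-6-[(triethylsilyl)oxy]octa-2,7-dienoate | C=C[C@@](C)(O[Si](CC)(CC)CC)CC/C=C(\C)C(=O)OCC
F8 | step 9 | 3-furyllithium | [Li]c1ccoc1
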